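**Plan**

- Retrosynthesis: the C1'=C2' enone is moved back to C2'=C3', the aryl ketone to a benzylic carbinol and the side-chain carbinol to a lactone carbonyl. The bicyclic lactone so revealed is cut at C1'–C6' and C4'–C5' (Diels–Alder), then at the ester C–O, the C8–carbinol bond, C6–prenyl, C8–CHO and the pyranone ring.
- Enabling feature: on the cyclohexene the C5' methyl and the C6' 1-hydroxyethyl group are cis, and the carbinol carbon and the ketone carbon are 1,4-related (C–C6'–C1'–C). The carbinol oxygen can therefore bridge them as a five-membered lactone, which ties a (Z)-but-2-enoate to a 1-arylpentadienyl unit.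
- Forward: Pechmann condensation builds the coumarin; C8 is formylated and C6 prenylated; a dienylzinc adds to the aldehyde; esterification and alkyne semi-reduction give the triene. One cycloaddition then closes the cyclohexene and the γ-lactone. The lactone is opened to the methyl carbinol, the benzylic carbinol is oxidised and the alkene is moved into conjugation.
- Stereochemistry: the benzylic centre comes from a ligand-controlled alkenylzinc addition. Together with the Z geometry it sets C5'/C6' in the cycloaddition and is then erased (C=O and sp2 C1'). The side-chain carbinol comes from a CBS reduction.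

Key step: step 9

Remark: the cycloaddition is planned on the premise that the exo (trans-fused) mode, with the carbinol hydrogen eclipsing the diene, is preferred; the (R) configuration of carbinol 12 follows from that premise.

**Route**

Step 1
Reactants: 1 5-methoxyresorcinol; 2 ethyl 2-methyl-3-oxobutanoate
Product: 3 7-hydroxy-5-methoxy-3,4-dimethylcoumarin
Conditions: H2SO4 (75%), 0 °C → rt; recrystallisation
Reagents that add atoms: none
Why: Pechmann condensation (transesterification, ring hydroxyalkylation, dehydration); closure at either of the two equivalent carbons between OH and OMe should give mainly the 7-hydroxy-5-methoxy isomer, the 5-hydroxy-7-methoxy isomer being removed by crystallisation.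

Step 2
Reactants: 3 7-hydroxy-5-methoxy-3,4-dimethylcoumarin
Product: 4 7-hydroxy-5-methoxy-3,4-dimethyl-2-oxo-2H-chromene-8-carbaldehyde
Conditions: hexamethylenetetramine, TFA, 85 °C; then H2O, 60 °C
Reagents that add atoms: hexamethylenetetramine C1N2CN3CN1CN(C2)C3; water O
Why: Duff ortho-formylation of the phenol; as in other 7-hydroxycoumarins attack should occur at C8, where the C7–C8 bond has the higher double-bond character, and the lactone and the aryl methyl ether are inert to TFA.

Step 3
Reactants: 4 7-hydroxy-5-methoxy-3,4-dimethyl-2-oxo-2H-chromene-8-carbaldehyde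
Product: 5 7-hydroxy-6-iodo-5-methoxy-3,4-dimethyl-2-oxo-2H-chromene-8-carbaldehyde
Conditions: NIS, TFA (cat.), MeCN, 0 °C → rt
Reagents that add atoms: N-iodosuccinimide O=C1CCC(=O)N1I
Why: electrophilic aromatic iodination at C6, the only unsubstituted ring carbon, which is activated by the ortho hydroxyl and methoxy groups; C3 and C4 are blocked by methyl groups.

Step 4
Reactants: 5 7-hydroxy-6-iodo-5-methoxy-3,4-dimethyl-2-oxo-2H-chromene-8-carbaldehyde
Product: 6 6-iodo-5-methoxy-7-(methoxymethoxy)-3,4-dimethyl-2-oxo-2H-chromene-8-carbaldehyde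
Conditions: MOMCl, iPr2NEt, CH2Cl2, 0 °C → rt
Reagents that add atoms: chloromethyl methyl ether COCCl
Why: O-alkylation of the phenol (acetal formation); the MOM ether should survive the organometallic reagents, heat and base that follow and is removed last by mild acid.

Step 5
Reactants: 6 6-iodo-5-methoxy-7-(methoxymethoxy)-3,4-dimethyl-2-oxo-2H-chromene-8-carbaldehyde; 7 tributyl(3-methylbut-2-en-1-yl)stannane
Product: 8 5-methoxy-7-(methoxymethoxy)-3,4-dimethyl-6-(3-methylbut-2-en-1-yl)-2-oxo-2H-chromene-8-carbaldehyde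
Conditions: Pd(PPh3)4 (5 mol%), DMF, 90 °C
Reagents that add atoms: none
Why: Stille coupling of the aryl iodide with the allylic stannane, which under catalysis by zerovalent palladium should transfer the prenyl group at its α-carbon (linear isomer); aldehyde, lactone and acetal are tolerated.

Step 6
Reactants: 8 5-methoxy-7-(methoxymethoxy)-3,4-dimethyl-6-(3-methylbut-2-en-1-yl)-2-oxo-2H-chromene-8-carbaldehyde; 9 but-1-en-3-yne
Product: 12 8-[(1R,2E)-1-hydroxypenta-2,4-dien-1-yl]-5-methoxy-7-(methoxymethoxy)-3,4-dimethyl-6-(3-methylbut-2-en-1-yl)coumarin, via (E)-butadienyldicyclohexylborane 10 (not isolated), via (E)-butadienyl(methyl)zinc 11 (not isolated)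
Conditions: Cy2BH, toluene, 0 °C → rt; Me2Zn, −78 °C; (+)-MIB (5 mol%), then 8, −20 → 0 °C; aq. NH4Cl
Reagents that add atoms: none
Why: syn hydroboration of the alkyne terminus of the enyne gives the (E)-dienylborane, boron-to-zinc exchange gives the alkenylzinc, and the amino-alcohol-catalysed asymmetric alkenylzinc addition sets the carbinol centre; (+)-MIB, the enantiomer of the ligand that gives (S)-1-phenylpropanol from PhCHO and Et2Zn, should deliver the dienyl group to the Re face and give the (R)-alcohol.

Step 7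
Reactants: 12 the (R)-dienyl carbinol; 13 but-2-ynoic acid
Product: 14 (1R,2E)-1-[5-methoxy-7-(methoxymethoxy)-3,4-dimethyl-6-(3-methylbut-2-en-1-yl)-2-oxo-2H-chromen-8-yl]penta-2,4-dien-1-yl but-2-ynoate
Conditions: DCC, DMAP (5 mol%), CH2Cl2, −20 → 0 °C
Reagents that add atoms: none
Why: Steglich esterification; an alkynoic acid is used because it cannot lose alkene geometry under DMAP, and the near-neutral conditions should avoid ionisation of the benzylic, dienylic alcohol.

Step 8
Reactants: 14 the dienyl but-2-ynoate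
Product: 15 (1R,2E)-1-[5-methoxy-7-(methoxymethoxy)-3,4-dimethyl-6-(3-methylbut-2-en-1-yl)-2-oxo-2H-chromen-8-yl]penta-2,4-dien-1-yl (2Z)-but-2-enoate
Conditions: H2 (1 atm), Pd/CaCO3 poisoned with Pb(OAc)2 (Lindlar catalyst), quinoline, EtOAc, rt, stopped after one equivalent of H2
Reagents that add atoms: none
Why: Lindlar semi-hydrogenation adds H2 syn to the alkyne and should give the (Z)-enoate; the poisoned catalyst reduces the alkyne faster than the diene, the prenyl group or the allylic C–O bond.

Step 9
Reactants: 15 the (Z)-but-2-enoate of the (R)-dienyl carbinol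
Product: 16 (3R,3aR,7R,7aR)-3-[5-methoxy-7-(methoxymethoxy)-3,4-dimethyl-6-(3-methylbut-2-en-1-yl)-2-oxo-2H-chromen-8-yl]-7-methyl-3a,6,7,7a-tetrahydro-2-benzofuran-1(3H)-one (trans-fused; aryl cis to H-3a; methyl cis to the lactone carbonyl)
Conditions: PhMe (0.01 M), BHT (0.1 equiv), sealed vessel, 165 °C; chromatographic removal of minor fusion isomers
Reagents that add atoms: none
Why: Heating brings the (Z)-crotonate under the diene through the s-cis ester conformer, and a concerted, asynchronous [4+2] cycloaddition forms C1'–C6' and C4'–C5'; the closest known reaction type is the ester-tethered intramolecular Diels–Alder reaction of pentadienyl acrylates. The cyclohexene closes as the cycloadduct ring and the γ-lactone closes in the same event as a fused five-membered ring through the three-atom C–O–C(=O) tether (type 1, fused mode). C7 and C7a (later C5' and C6') are cis because the Z geometry of the dienophile is transferred suprafacially, and their absolute sense follows from the (R)-carbinol centre, whose hydrogen eclipses the diene (least allylic strain) so that the hindered aryl group points away from the incoming dienophile. C3a arises from the exo (tether anti) transition state and gives the trans ring fusion; C3 and C3a are erased later, but together they decide which dienophile face is used, so the step needs both exo and facial selectivity. The exo mode should be favoured because it keeps the Z-methyl group and the tether carbonyl away from the diene, and the minor fusion isomers, which would lead to the mirror-image C5'/C6' pair, are removed here. Ionisation of the benzylic ester should be held back by the non-polar medium and by the two ortho substituents, which keep the aryl ring from stabilising a cation at this carbon.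

Step 10
Reactants: 16 the trans-fused lactone
Product: 17 (1R,2R,6R)-2-[(R)-hydroxy(aryl)methyl]-N-methoxy-N,6-dimethylcyclohex-3-ene-1-carboxamide (aryl = the MOM-protected coumarin-8-yl group)
Conditions: MeNH(OMe)·HCl, AlMe3, CH2Cl2, 0 °C → rt; aq. KNaC4H4O6 (potassium sodium tartrate)
Reagents that add atoms: N,O-dimethylhydroxylamine hydrochloride CNOC.Cl
Why: aminolysis of the lactone by the aluminium amide (Weinreb amide formation); the strained trans-fused γ-lactone should react before the conjugated, tetrasubstituted coumarin carbonyl, and its strain also disfavours re-closure.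

Step 11
Reactants: 17 the hydroxy Weinreb amide
Product: 18 1-[(1R,2R,6R)-2-[(R)-hydroxy(aryl)methyl]-6-methylcyclohex-3-en-1-yl]ethan-1-one
Conditions: MeMgBr (3.5 equiv), THF, −40 → 0 °C; aq. NH4Cl
Reagents that add atoms: methylmagnesium bromide C[Mg]Br
Why: Grignard addition to the Weinreb amide stops at the ketone because the chelated tetrahedral intermediate survives until work-up; one equivalent is spent on the hydroxyl group, and at low temperature the coumarin carbonyl should be spared.

Step 12
Reactants: 18 the hydroxy methyl ketone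
Product: 19 (1S)-1-[(1R,2R,6R)-2-[(R)-hydroxy(aryl)methyl]-6-methylcyclohex-3-en-1-yl]ethan-1-ol
Conditions: (R)-2-methyl-CBS-oxazaborolidine (20 mol%), catecholborane (2.5 equiv), toluene, −78 → −40 °C
Reagents that add atoms: none
Why: Corey–Bakshi–Shibata reduction under reagent control; with the ring carbon as the large and methyl as the small substituent the (R)-oxazaborolidine should deliver hydride to give the (S)-carbinol, and catecholborane at low temperature does not hydroborate the alkenes.

Step 13
Reactants: 19 the diol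
Product: 20 [(1R,5R,6R)-6-[(1S)-1-hydroxyethyl]-5-methylcyclohex-2-en-1-yl](aryl)methanone
Conditions: MnO2 (activated, excess), CH2Cl2, rt
Reagents that add atoms: none
Why: MnO2 oxidises benzylic alcohols selectively, so the saturated secondary carbinol should be left untouched; the benzylic stereocentre is removed here.

Step 14
Reactants: 20 the β,γ-unsaturated aryl ketone
Product: 21 8-{[(5R,6R)-6-[(1S)-1-hydroxyethyl]-5-methylcyclohex-1-en-1-yl]carbonyl}-5-methoxy-7-(methoxymethoxy)-3,4-dimethyl-6-(3-methylbut-2-en-1-yl)coumarin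
Conditions: DBU (0.3 equiv), CH2Cl2, rt
Reagents that add atoms: none
Why: base-mediated isomerisation of the β,γ-unsaturated ketone through its dienolate (deprotonation at the doubly activated C1'–H, protonation at C3') to the conjugated trisubstituted enone; C6'–H is not acidified by the carbonyl, so the C5'/C6' pair should be retained while the ring-fusion-derived centre disappears.

Step 15
Reactants: 21 the MOM-protected enone
Product: 22 the target, 7-hydroxy-8-{[(5R,6R)-6-[(1S)-1-hydroxyethyl]-5-methylcyclohex-1-en-1-yl]carbonyl}-5-methoxy-3,4-dimethyl-6-(3-methylbut-2-en-1-yl)coumarin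
Conditions: HCl (2 M aq.), MeOH–THF, rt
Reagents that add atoms: none
Why: acid-catalysed cleavage of the aryl MOM acetal, eased by the ortho carbonyl group that hydrogen-bonds the released phenol; dilute acid at room temperature should spare the prenyl group, the secondary alcohol and the enone.

**Compound list**

1 | 5-methoxyresorcinol | COc1cc(O)cc(O)c1 | starting material
2 | ethyl 2-methyl-3-oxobutanoate | CCOC(=O)C(C)C(C)=O | starting material
3 | 7-hydroxy-5-methoxy-3,4-dimethylcoumarin | COc1cc(O)cc2oc(=O)c(C)c(C)c12 | intermediate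
4 | 7-hydroxy-5-methoxy-3,4-dimethyl-2-oxo-2H-chromene-8-carbaldehyde | COc1cc(O)c(C=O)c2oc(=O)c(C)c(C)c12 | intermediate
5 | 7-hydroxy-6-iodo-5-methoxy-3,4-dimethyl-2-oxo-2H-chromene-8-carbaldehyde | COc1c(I)c(O)c(C=O)c2oc(=O)c(C)c(C)c12 | intermediate
6 | 6-iodo-5-methoxy-7-(methoxymethoxy)-3,4-dimethyl-2-oxo-2H-chromene-8-carbaldehyde | COc1c(I)c(OCOC)c(C=O)c2oc(=O)c(C)c(C)c12 | intermediate
7 | tributyl(3-methylbut-2-en-1-yl)stannane | CCCC[Sn](CCCC)(CCCC)CC=C(C)C | starting material
8 | 5-methoxy-7-(methoxymethoxy)-3,4-dimethyl-6-(3-methylbut-2-en-1-yl)-2-oxo-2H-chromene-8-carbaldehyde | COc1c(CC=C(C)C)c(OCOC)c(C=O)c2oc(=O)c(C)c(C)c12 | intermediate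
9 | but-1-en-3-yne | C=CC#C | starting material
10 | [(1E)-buta-1,3-dien-1-yl]dicyclohexylborane | C=C/C=C/B(C1CCCCC1)C1CCCCC1 | intermediate (not isolated)
11 | [(1E)-buta-1,3-dien-1-yl](methyl)zinc | C=C/C=C/[Zn]C | intermediate (not isolated)
12 | 8-[(1R,2E)-1-hydroxypenta-2,4-dien-1-yl]-5-methoxy-7-(methoxymethoxy)-3,4-dimethyl-6-(3-methylbut-2-en-1-yl)coumarin | O[C@@H](c1c(OCOC)c(CC=C(C)C)c(OC)c2c(C)c(C)c(=O)oc12)/C=C/C=C | intermediate
13 | but-2-ynoic acid | CC#CC(O)=O | starting material
14 | (1R,2E)-1-(coumarin-8-yl)penta-2,4-dien-1-yl but-2-ynoate (coumarin substituted as in 12) | CC#CC(=O)O[C@@H](c1c(OCOC)c(CC=C(C)C)c(OC)c2c(C)c(C)c(=O)oc12)/C=C/C=C | intermediate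
15 | (1R,2E)-1-(coumarin-8-yl)penta-2,4-dien-1-yl (2Z)-but-2-enoate (coumarin substituted as in 12) | C/C=C\C(=O)O[C@@H](c1c(OCOC)c(CC=C(C)C)c(OC)c2c(C)c(C)c(=O)oc12)/C=C/C=C | intermediate
16 | (3R,3aR,7R,7aR)-3-(coumarin-8-yl)-7-methyl-3a,6,7,7a-tetrahydro-2-benzofuran-1(3H)-one, trans-fused | O=C1O[C@@H](c3c(OCOC)c(CC=C(C)C)c(OC)c4c(C)c(C)c(=O)oc34)[C@@H]2C=CC[C@@H](C)[C@@H]12 | intermediate
17 | (1R,2R,6R)-2-[(R)-(coumarin-8-yl)(hydroxy)methyl]-N-methoxy-N,6-dimethylcyclohex-3-ene-1-carboxamide | O[C@@H](c3c(OCOC)c(CC=C(C)C)c(OC)c4c(C)c(C)c(=O)oc34)[C@@H]2C=CC[C@@H](C)[C@H]2C(=O)N(C)OC | intermediate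
18 | 1-[(1R,2R,6R)-2-[(R)-(coumarin-8-yl)(hydroxy)methyl]-6-methylcyclohex-3-en-1-yl]ethan-1-one | O[C@@H](c3c(OCOC)c(CC=C(C)C)c(OC)c4c(C)c(C)c(=O)oc34)[C@@H]2C=CC[C@@H](C)[C@H]2C(C)=O | intermediate
19 | (1S)-1-[(1R,2R,6R)-2-[(R)-(coumarin-8-yl)(hydroxy)methyl]-6-methylcyclohex-3-en-1-yl]ethan-1-ol | O[C@@H](c3c(OCOC)c(CC=C(C)C)c(OC)c4c(C)c(C)c(=O)oc34)[C@@H]2C=CC[C@@H](C)[C@H]2[C@H](C)O | intermediate
20 | (coumarin-8-yl)[(1R,5R,6R)-6-[(1S)-1-hydroxyethyl]-5-methylcyclohex-2-en-1-yl]methanone | O=C(c3c(OCOC)c(CC=C(C)C)c(OC)c4c(C)c(C)c(=O)oc34)[C@@H]2C=CC[C@@H](C)[C@H]2[C@H](C)O | intermediate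
21 | 8-{[(5R,6R)-6-[(1S)-1-hydroxyethyl]-5-methylcyclohex-1-en-1-yl]carbonyl}-5-methoxy-7-(methoxymethoxy)-3,4-dimethyl-6-(3-methylbut-2-en-1-yl)coumarin | COc1c(CC=C(C)C)c(OCOC)c(C(=O)C2=CCC[C@@H](C)[C@H]2[C@H](C)O)c2oc(=O)c(C)c(C)c12 | intermediate
22 | 7-hydroxy-8-{[(5R,6R)-6-[(1S)-1-hydroxyethyl]-5-methylcyclohex-1-en-1-yl]carbonyl}-5-methoxy-3,4-dimethyl-6-(3-methylbut-2-en-1-yl)coumarin | COc1c(CC=C(C)C)c(O)c(C(=O)C2=CCC[C@@H](C)[C@H]2[C@H](C)O)c2oc(=O)c(C)c(C)c12 | target

**Step count**

Total: 15 steps. Longest linear sequence: 15 steps (1 → 22); compounds 2, 7, 9 and 13 are bought.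

**Steps most likely to fail**

1. Step 9. The exo preference of the tether may be weak or inverted, giving fusion isomers whose C5'/C6' pairs become mirror images once C3 and C3a are erased. The acyloxy group may also migrate along the pentadienyl system at the temperature needed. Fallback, setting out from aldehyde 8 and returning at enone 21: the sense of the sacrificial centre is inverted and the endo mode is used instead.
   - The step 6 protocol with (−)-MIB gives the (S)-dienyl carbinol F1.
   - Esterification with 13 and semi-hydrogenation as in steps 7 and 8 give the but-2-ynoate F2 and the (Z)-but-2-enoate F3.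
   - Cycloaddition through the endo mode, again with the carbinol hydrogen eclipsing the diene, gives the cis-fused lactone F4, which carries the same C7/C7a configuration as 16.
   - The operations of steps 10 to 13 then give the Weinreb amide F5, the methyl ketone F6, the diol F7 and the β,γ-unsaturated ketone F8 (the C1' epimer of 20).
   - DBU converts F8 into 21.

2. Step 6. A ligand-free or chelation-controlled background addition to the aldehyde, which is flanked by two oxygen substituents, may erode the enantioselectivity, and the borane may also add to the vinyl group of the enyne. Fallback, setting out from aldehyde 8 and returning at carbinol 12: the stereocentre is set by reduction instead of addition.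
   - Dienylzinc 11 is added with achiral 2-(dimethylamino)ethanol as promoter to give the racemic dienyl carbinol F9.
   - MnO2 oxidises it to the aryl dienyl ketone F10.
   - Reduction with 2-methyl-CBS-oxazaborolidine of the appropriate hand and catecholborane at −78 °C, on the premise that the twisted, doubly ortho-substituted aryl group differs enough in effective size from the dienyl substituent, gives 12.

3. Step 11. The Grignard reagent may attack the coumarin lactone, or the magnesium alkoxide may return onto the amide and re-form the lactone, in competition with ketone formation. Fallback, setting out from lactone 16 and returning at ketone 18: the methyl group is introduced by a palladium-catalysed coupling that leaves lactones alone.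
   - AlMe3 and EtSH in CH2Cl2 open the lactone to the hydroxy S-ethyl thioester F11.
   - Fukuyama coupling with MeZnI and PdCl2(PPh3)2 in toluene–THF at rt gives 18.

**Further compounds**

F1 | step 9 | 8-[(1S,2E)-1-hydroxypenta-2,4-dien-1-yl]-5-methoxy-7-(methoxymethoxy)-3,4-dimethyl-6-(3-methylbut-2-en-1-yl)coumarin (enantiomer of 12) | O[C@H](c1c(OCOC)c(CC=C(C)C)c(OC)c2c(C)c(C)c(=O)oc12)/C=C/C=C
F2 | step 9 | (1S,2E)-1-(coumarin-8-yl)penta-2,4-dien-1-yl but-2-ynoate | CC#CC(=O)O[C@H](c1c(OCOC)c(CC=C(C)C)c(OC)c2c(C)c(C)c(=O)oc12)/C=C/C=C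
F3 | step 9 | (1S,2E)-1-(coumarin-8-yl)penta-2,4-dien-1-yl (2Z)-but-2-enoate | C/C=C\C(=O)O[C@H](c1c(OCOC)c(CC=C(C)C)c(OC)c2c(C)c(C)c(=O)oc12)/C=C/C=C
F4 | step 9 | (3S,3aS,7R,7aR)-3-(coumarin-8-yl)-7-methyl-3a,6,7,7a-tetrahydro-2-benzofuran-1(3H)-one, cis-fused | O=C1O[C@H](c3c(OCOC)c(CC=C(C)C)c(OC)c4c(C)c(C)c(=O)oc34)[C@H]2C=CC[C@@H](C)[C@@H]12
F5 | step 9 | (1R,2S,6R)-2-[(S)-(coumarin-8-yl)(hydroxy)methyl]-N-methoxy-N,6-dimethylcyclohex-3-ene-1-carboxamide | O[C@H](c3c(OCOC)c(CC=C(C)C)c(OC)c4c(C)c(C)c(=O)oc34)[C@H]2C=CC[C@@H](C)[C@H]2C(=O)N(C)OC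
F6 | step 9 | 1-[(1R,2S,6R)-2-[(S)-(coumarin-8-yl)(hydroxy)methyl]-6-methylcyclohex-3-en-1-yl]ethan-1-one | O[C@H](c3c(OCOC)c(CC=C(C)C)c(OC)c4c(C)c(C)c(=O)oc34)[C@H]2C=CC[C@@H](C)[C@H]2C(C)=O
F7 | step 9 | (1S)-1-[(1R,2S,6R)-2-[(S)-(coumarin-8-yl)(hydroxy)methyl]-6-methylcyclohex-3-en-1-yl]ethan-1-ol | O[C@H](c3c(OCOC)c(CC=C(C)C)c(OC)c4c(C)c(C)c(=O)oc34)[C@H]2C=CC[C@@H](C)[C@H]2[C@H](C)O
F8 | step 9 | (coumarin-8-yl)[(1S,5R,6R)-6-[(1S)-1-hydroxyethyl]-5-methylcyclohex-2-en-1-yl]methanone (C1' epimer of 20) | O=C(c3c(OCOC)c(CC=C(C)C)c(OC)c4c(C)c(C)c(=O)oc34)[C@H]2C=CC[C@@H](C)[C@H]2[C@H](C)O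
F9 | step 6 | racemic 8-[(2E)-1-hydroxypenta-2,4-dien-1-yl]-5-methoxy-7-(methoxymethoxy)-3,4-dimethyl-6-(3-methylbut-2-en-1-yl)coumarin | OC(c1c(OCOC)c(CC=C(C)C)c(OC)c2c(C)c(C)c(=O)oc12)/C=C/C=C
F10 | step 6 | (2E)-1-(coumarin-8-yl)penta-2,4-dien-1-one | O=C(c1c(OCOC)c(CC=C(C)C)c(OC)c2c(C)c(C)c(=O)oc12)/C=C/C=C
F11 | step 11 | S-ethyl (1R,2R,6R)-2-[(R)-(coumarin-8-yl)(hydroxy)methyl]-6-methylcyclohex-3-ene-1-carbothioate | O[C@@H](c3c(OCOC)c(CC=C(C)C)c(OC)c4c(C)c(C)c(=O)oc34)[C@@H]2C=CC[C@@H](C)[C@H]2C(=O)SCC
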